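| setting | south | west | Wednesday's | Sunday's |
|---|---|---|---|---|
| starting material | 0.059 M | 0.059 M | 0.059 M | 0.059 M |
| partner | 0.147 M | 0.147 M | 0.147 M | 0.147 M |
| second substrate | 0.059 M | 0.059 M | 0.0590 M | 0.0590 M |
| catalyst | 32 µM | 32 µM | 32 µM | 32 µM |
| added ligand | 16 µM | 36 µM | 24 µM | 24 µM |
| temperature | 0 °C | 20 °C | 5 °C | 35 °C |
| remark | run made earlier | run made earlier |  |  |
| time |  |  | 10 h | 10 h |

- south (time / h: target / %, starting material / %): 2.50: 16.5, 81.0; 5.00: 26.9, 66.7; 8.00: 34.5, 57.6; 10.0: 36.6, 50.8; 12.0: 37.5, 47.5
- west (time / h: target / %, starting material / %): 1.33: 32.7, 62.2; 2.50: 36.6, 48.1; 4.00: 41.4, 35.8; 5.00: 41.8, 33.5; 6.00: 40.2, 27.1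

(readings scatter by 1 percentage point)

1. which flask leads in amount of target, in percent of the starting material charged ("all alike" within 1.5 percentage points) (Wednesday's / Sunday's / all alike)
2. how much target is there at the end, in percent of the starting material charged: Wednesday's
3. how much target is there at the end, in percent of the starting material charged: Sunday's



- In a one-step world, each starting material lost becomes target, so I need only the speed. The first readings give an apparent loss constant of 0.0843 /h in the south run and 0.357 /h in the west run, with temperature and ligand changed together. Scaled to Wednesday's temperature, this speeds the south run by 1.43. That leaves 37.8% of the starting material at 10 h, and this world would hold 62.2% target.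
- The readings refuse that world: at 6.00 h the west run's starting material and target add up to 67.3%, so a further step uses up target.
- West target stands about still near 5.00 h, where making equals loss. There [starting material]/[target] reads the selectivity factor s, the rate constant of target's loss over that of its making: 0.801.
- I assume both steps use partner and catalyst alike, so these cancel. With x the fraction of starting material left, target is then (x^s − x)/(1 − s) of the charge.
- The south run tests this at 10.0 h: the curve gives 36.8%, the reading 36.6%. For Wednesday's flask the one-step figure falls to 40.6%.
- The rest moves speed and the end. I take added ligand to alter speed, not the curve. If the second substrate takes its full charge of partner, the partner left allows 1.49 equivalents on the starting material, fewer than the 2 that full over-reaction costs, so on this reckoning partner is the limiting reagent. Each x costs 2(1 − x) − target equivalents. Wednesday's flask needs 0.837, less than that, so its partner lasts.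
- Sunday's 10 h counts for about 29.5 h of the west run, so I place it near its end state. Trying x = 10.0%, the curve gives 29.2% target and a cost of 1.51 equivalents, close to the allowance. I commit to a little above that for Sunday's flask, with Wednesday's ahead.
- The forecast names Wednesday's, with 38% and 34%, figures that differ from mine, and says of Sunday's flask “this runs to the cap quickly, well past the peak”.
- The flasks give 39.7% in Wednesday's and 31.5% in Sunday's, so Wednesday's leads.

    starting material + partner + catalyst → catalyst + target (k = 39000 /M²/h, Ea = 45.0 kJ/mol)
    second substrate + partner + catalyst → catalyst + second product (k = 64000 /M²/h, Ea = 43.0 kJ/mol)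
    catalyst + added ligand ⇌ idle complex, settled at all times (K = 19000 /M, ΔH = −90.0 kJ/mol)
    partner + catalyst + target → catalyst + over-reaction product (k = 31000 /M²/h, Ea = 45.0 kJ/mol)
    (constants at 5 °C)

- Wednesday's flask has 42.5% of its starting material left at 10.0 h, more than my 37.8%, and on that amount the curve gives 39.6%. The neighbouring flask is Wednesday's with 0.15 M of starting material, which makes the partner 0.980 equiv and the second substrate 0.393 equiv. It keeps 54.1% of its starting material at 10.0 h, so the same s gives 35.4% target. That flask holds 35.4%.

The data stem from a simulated flask for substances that don't exist; the scatter is artificial.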